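The green run stopped at 20.0 min with 61.9% of its substrate left, and I had to decide what to charge next: could the following flasks carry less free catalyst than green's 0.41 mol%, and still convert as much in the time allowed?

| flask | substrate | gas phase | free catalyst | remark | time |
|---|---|---|---|---|---|
| green | 0.10 M | 6.6 mM (held) | 0.41 mol% | run made earlier |  |
| cedar | 0.10 M | 6.6 mM (held) | 0.1 mol% |  | 30 min |
| larch | 0.10 M | 6.6 mM (held) | 0.15 mol% |  | 30 min |
| oak | 0.10 M | 6.6 mM (held) | 0.25 mol% |  | 30 min |
| birch | 0.10 M | 6.6 mM (held) | 0.3 mol% |  | 30 min |

green run (percent of the substrate charged)

| time / min | product / % | substrate / % |
|---|---|---|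
| 2.00 | 3.5 | 95.2 |
| 5.00 | 9.9 | 92.3 |
| 10.0 | 20.0 | 82.1 |
| 15.0 | 28.0 | 71.5 |
| 20.0 | 38.0 | 61.9 |

(readings scatter by 1 percentage point)

- the analysis behind the earlier runs scatters by 1 percentage point, standard deviation
- at the start none of the gas phase is in solution
- "hardly changes" means that all values lie within two and a half points (for a concentration: within two and a half percent of the largest)
- no earlier run changes the charge of free catalyst; that part of a forecast is a guess

* amount of product at the end, in percent of the substrate charged for cedar, larch, oak, birch, in this order
* how that number moves from the first to the last of them (rises all the way / hardly changes / falls all the way / rises, then falls / falls, then rises)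

I began by counting how often the solution's gas had been replaced. Green had made 38.0 mM of product, and a solution at saturation holds 6.6 mM of dissolved gas. Assuming one gas taken up per product, I estimated that the gas taken up equalled 5.76 saturated solutions, so the crossing from gas phase into solution had to keep working during the run.

The green slope also stayed straight while substrate fell from 95.2% to 61.9%, and the crossing is a step that contains no substrate. I read the crossing as the likely rate-limiting step, although free catalyst fully occupied by substrate would give the same line, and green cannot separate the two.

So I carried one quantity, the ceiling: the product a flask reaches in the time allowed if gas crosses at green's pace, read from green's last reading as 57.0%. To reach it, the free catalyst charged in cedar had to turn over, on average, 4.10 times as fast as in green, and green showed what its catalyst did, not what it could do. I therefore committed to the ceiling for all four flasks, with cedar somewhat under it and the row rising slightly, and I decided to charge the thin loadings.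

The forecast, taking “the usual first-order dependence on catalyst”, gave 14%, 21%, 35% and 42%, rises all the way, which lies below my reckoning at each flask.

The flasks gave 51.4%, 53.5%, 55.3% and 55.8%, rises all the way.

    gas phase ⇌ dissolved gas, rate k1*(csat - [dissolved gas]) (kL = 0.300 min⁻¹)
    dissolved gas ⇌ dormant form (K = 10.0, k = 0.00670 min⁻¹)
    dissolved gas → decomposed reagent (k = 0.0600 min⁻¹)
    substrate + dissolved gas + free catalyst → free catalyst + product (k = 4.00 × 10⁵ M⁻² min⁻¹)
    2 free catalyst → spent catalyst (k = 23.0 M⁻¹ min⁻¹)

Against the ceiling of 57.0%, cedar reached 90.2% of it and birch 97.9%. Cedar ended with 9.40 × 10⁻⁴ M of dissolved gas, more than the 4.76 × 10⁻⁴ M in birch. The drag of the crossing is the largest single effect on the rise from cedar to birch, which is 4.5 percentage points with that drag and shrinks to 0.063 points without it.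

The numbers in the tables were computed for an exercise, and the scatter is random.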